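**Plan**

Numbering is that of eudesmane: ring B = C1–C5 and C10, ring A = C5–C10, C14 = methyl on C10, C15 = carbon on C4, and β = the face of C14. The feature that makes the key step possible is that the C5–C10 fusion bond is ringed by oxygen on C1 and C4 (ring B) and on C6 and C9 (ring A), so ring B reads as a 1,4-benzoquinone and C6–C7(i-Pr)=C8–C9 as the residue of a 1,4-dioxygenated diene.
Retrosynthesis: cut the three orthoester C–O bonds (to a 4α,6α,15-triol and trimethyl orthocinnamate), then the C4–O and C15–O bonds and C4=C15 (back to a C4 ketone), then C9–C10 and C5–C6 of ring A.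
Forward: ring B is bought as 2-methoxy-6-methylphenol and oxidised to the quinone, ring A is fused onto it in one [4+2] step, the C2 methoxy group is excised, and the orthoester cage is closed last.
Stereochemistry: C10 and C6 come from the catalysed endo cycloaddition, C5 from equilibration to the trans-decalin, and C4 from dihydroxylation on the face away from C14.
C1 and C9 come from hydride attack away from C14, C7 from hydrogenation steered by the 9β-hydroxyl, and the orthoester carbon from the cage.

Key step: step 5

The BINOL-derived titanium catalyst is used as the enantiomer that opens the quinone face giving the C10 configuration drawn.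

**Route**

Step 1
Reactants: 1 3-methylbutanal (isovaleraldehyde)
Product: 2 (E)-N-tert-butyl-3-methylbutan-1-imine
Conditions: t-BuNH2, MgSO4, Et2O, 0 °C to rt
Reagents that add atoms: tert-butylamine, CC(C)(C)N
Why: Condensation of the aldehyde with a primary amine (imine formation) masks the carbonyl so that its α-carbon can be metalated without self-aldolisation, and no stereocentre is formed.

Step 2
Reactants: 2 (E)-N-tert-butyl-3-methylbutan-1-imine; 3 (tert-butyldimethylsilyloxy)acetaldehyde
Product: 6 (E)-4-(tert-butyldimethylsilyloxy)-2-isopropylbut-2-enal, via lithiated imine 4 (not isolated), via aldol adduct 5 (not isolated)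
Conditions: LiN(i-Pr)2, THF, −78 to 0 °C; 3, −78 °C; aq. oxalic acid, rt
Reagents that add atoms: water, O
Why: Directed aldol condensation through the lithium aza-enolate joins C7 to C8 without self-condensation of either aldehyde, and hydrolysis of the imine with loss of water under equilibrating acid gives the conjugated enal in its more stable E form, the CH2OSi group lying cis to isopropyl and trans to CHO.

Step 3
Reactants: 6 (E)-4-(tert-butyldimethylsilyloxy)-2-isopropylbut-2-enal
Product: 8 (1E,3E)-1-(tert-butyldimethylsilyloxy)-4-(tert-butyldiphenylsilyloxy)-3-isopropylbuta-1,3-diene, via potassium dienolate 7 (not isolated)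
Conditions: KN(SiMe3)2, THF, −78 °C; t-BuPh2SiCl, −78 °C to rt
Reagents that add atoms: tert-butyl(chloro)diphenylsilane, CC(C)(C)[Si](Cl)(c1ccccc1)c1ccccc1
Why: γ-Deprotonation and O-silylation of the dienolate (silyl dienol ether formation) should give the E,E diene because the s-trans enal holds O6 trans to C8 and allylic 1,3-strain against the isopropyl group turns the C9 silyloxy group away from C7 in the deprotonation, so both oxygens sit on the outside of the diene.

Step 4
Reactants: 9 2-methoxy-6-methylphenol
Product: 10 2-methoxy-6-methyl-1,4-benzoquinone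
Conditions: O2 (1 atm), Co(salen) [Co(C16H14N2O2)] (5 mol%), DMF, rt
Reagents that add atoms: dioxygen, O=O
Why: Cobalt–salen-catalysed aerobic oxidation of a phenol whose two ortho positions are blocked delivers the para-quinone.

Step 5
Reactants: 8 (1E,3E)-1-(tert-butyldimethylsilyloxy)-4-(tert-butyldiphenylsilyloxy)-3-isopropylbuta-1,3-diene; 10 2-methoxy-6-methyl-1,4-benzoquinone
Product: 11 9α-(tert-butyldimethylsilyloxy)-6α-(tert-butyldiphenylsilyloxy)-2-methoxy-15-nor-5β-eudesma-2,7-diene-1,4-dione (cis-fused; H5 and C14 on one face and both silyloxy groups on the other)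
Conditions: (BINOLate)TiCl2 (20 mol%, whichever enantiomer leads to the drawn adduct), CH2Cl2, −78 to −30 °C
Reagents that add atoms: none
Why: This is a Lewis-acid-catalysed quinone Diels–Alder reaction, concerted but asynchronous and closest in type to known (BINOLate)TiCl2-promoted additions of 1-oxygenated dienes to substituted benzoquinones: titanium (tetravalent) chelated by the C1 carbonyl and the C2 methoxy group activates the methyl-bearing C5=C10 alkene (the methoxy-bearing alkene is a deactivated vinylogous ester) and makes C5 its electrophilic end. Ring A closes intermolecularly by suprafacial [4+2] addition, C5–C6 forming ahead of C9–C10, the bond that creates the quaternary centre. Regiochemistry is set because C6 is the nucleophilic terminus of 8: positive charge building at C7 is tertiary (isopropyl) and is relayed to the trialkylsilyloxy group on C9, whereas the diphenyl-substituted silyl ether on C6 is the weaker donor. C5 and C10 come out cis because the alkene geometry of the quinone is retained, and endo approach (diene over the C1 and C4 carbonyls) with the E,E diene places O6 and O9 both α, away from C14 and H5, which is already the target configuration at C6. The absolute configuration at C10 comes from the BINOLate ligand, which leaves one face of the chelated quinone open. The step therefore needs regio-, endo- and face-selectivity, supplied in turn by the chelate and isopropyl pairing, by secondary orbital overlap and by the chiral ligand.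

Step 6
Reactants: 11 9α-(tert-butyldimethylsilyloxy)-6α-(tert-butyldiphenylsilyloxy)-2-methoxy-15-nor-5β-eudesma-2,7-diene-1,4-dione
Product: 13 9α-(tert-butyldimethylsilyloxy)-6α-(tert-butyldiphenylsilyloxy)-15-nor-5β-eudesm-7-ene-1,4-dione (cis-fused), via 2-methoxy dione 12 (not isolated)
Conditions: SmI2 (5 equiv), THF–MeOH, −78 to 0 °C
Reagents that add atoms: none
Why: Samarium diiodide first reduces the electron-poor ene-dione alkene and then cleaves the C2–OMe bond next to the C1 ketone (reductive cleavage of an α-alkoxy ketone), methanol protonating the enolates at C2 and C3, so that the samarium enolates never involve C5 and the stereocentres at C5, C6, C9 and C10 are untouched.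

Step 7
Reactants: 13 9α-(tert-butyldimethylsilyloxy)-6α-(tert-butyldiphenylsilyloxy)-15-nor-5β-eudesm-7-ene-1,4-dione
Product: 14 9α-(tert-butyldimethylsilyloxy)-6α-(tert-butyldiphenylsilyloxy)-15-nor-5α-eudesm-7-ene-1,4-dione (trans-fused)
Conditions: DBU (0.5 equiv), toluene, 60 °C
Reagents that add atoms: none
Why: Base-mediated epimerisation through the C4 enolate, which reprotonates faster than it can expel the poor silyloxide leaving group from C6, should settle on the trans-decalin because either chair form of the cis isomer holds a ring B carbonyl carbon syn-axial to O9 or to O6 whereas the trans isomer has only C14 and O9 axial, so C5 becomes 5α-H.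

Step 8
Reactants: 14 9α-(tert-butyldimethylsilyloxy)-6α-(tert-butyldiphenylsilyloxy)-15-nor-5α-eudesm-7-ene-1,4-dione
Product: 15 9α-(tert-butyldimethylsilyloxy)-6α-(tert-butyldiphenylsilyloxy)-5α-eudesma-4(15),7-dien-1-one
Conditions: Zn, CH2Br2, TiCl4, THF–CH2Cl2, 0 °C to rt
Reagents that add atoms: dibromomethane, BrCBr
Why: Takai–Lombardo methylenation is non-basic, so C5 is not re-equilibrated and the β-silyloxy ketone does not eliminate, and it should choose the C4 carbonyl because C1 adjoins the quaternary C10 and is screened on its β face by C14 and on its α face by the axial silyloxy group on C9.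

Step 9
Reactants: 15 9α-(tert-butyldimethylsilyloxy)-6α-(tert-butyldiphenylsilyloxy)-5α-eudesma-4(15),7-dien-1-one
Product: 16 6α-(tert-butyldiphenylsilyloxy)-9α-hydroxy-5α-eudesma-4(15),7-dien-1-one
Conditions: HF·pyridine, pyridine, THF, 0 °C to rt
Reagents that add atoms: none
Why: Acidic fluoride removes the trialkylsilyl ether at C9 while the much more acid-stable tert-butyldiphenylsilyl ether at C6 stays (selective desilylation).

Step 10
Reactants: 16 6α-(tert-butyldiphenylsilyloxy)-9α-hydroxy-5α-eudesma-4(15),7-dien-1-one
Product: 17 6α-(tert-butyldiphenylsilyloxy)-5α-eudesma-4(15),7-diene-1,9-dione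
Conditions: Dess–Martin periodinane, CH2Cl2, rt
Reagents that add atoms: none
Why: Dess–Martin oxidation of the axial allylic alcohol gives the enone under neutral conditions and erases the C9 centre that the cycloaddition had set in the wrong sense.

Step 11
Reactants: 17 6α-(tert-butyldiphenylsilyloxy)-5α-eudesma-4(15),7-diene-1,9-dione
Product: 18 6α-(tert-butyldiphenylsilyloxy)-4α,15-dihydroxy-5α-eudesm-7-ene-1,9-dione
Conditions: OsO4 (2 mol%), N-methylmorpholine N-oxide, acetone–H2O, rt
Reagents that add atoms: osmium tetroxide, O=[Os](=O)(=O)=O; N-methylmorpholine N-oxide, C[N+]1([O-])CCOCC1; water, O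
Why: Catalytic osmylation (OsO4 with N-oxide reoxidant) takes the electron-rich 1,1-disubstituted C4=C15 alkene and leaves the electron-poor, hindered enone alkene, and it should attack the α face because the β face of C4 lies under the syn-axial C14 methyl, which makes O4 α (equatorial) and C15 β (axial).

Step 12
Reactants: 18 6α-(tert-butyldiphenylsilyloxy)-4α,15-dihydroxy-5α-eudesm-7-ene-1,9-dione
Product: 19 6α-(tert-butyldiphenylsilyloxy)-5α-eudesm-7-ene-1β,4α,9β,15-tetraol
Conditions: NaBH4, CeCl3·7H2O, MeOH, −78 to −20 °C
Reagents that add atoms: none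
Why: Luche reduction adds hydride 1,2 to the enone and to the C1 ketone from the α face (axial attack away from the angular methyl, C9 no longer carrying an axial group that would block C1), so both new hydroxyls should be equatorial and β, the low temperature keeping the transient β-hydroxy ketone from retro-aldol cleavage.

Step 13
Reactants: 19 6α-(tert-butyldiphenylsilyloxy)-5α-eudesm-7-ene-1β,4α,9β,15-tetraol
Product: 20 6α-(tert-butyldiphenylsilyloxy)-5α,7βH-eudesmane-1β,4α,9β,15-tetraol (7α-isopropyl)
Conditions: H2 (1 atm), [Ir(cod)(PCy3)(py)]PF6 (10 mol%), CH2Cl2, rt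
Reagents that add atoms: none
Why: Hydroxyl-directed homogeneous hydrogenation: cationic iridium bound to the allylic 9β-hydroxyl (the 1β- and 15-hydroxyls lie on the same side, the α face carries the bulky non-coordinating silyl ether and the tertiary 4α-hydroxyl is remote) should deliver both hydrogens to the β face of C7=C8, making H7 β and the isopropyl group α (axial) against the steric bias of C14.

Step 14
Reactants: 20 6α-(tert-butyldiphenylsilyloxy)-5α,7βH-eudesmane-1β,4α,9β,15-tetraol
Product: 21 5α,7βH-eudesmane-1β,4α,6α,9β,15-pentaol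
Conditions: Bu4NF, THF, rt to 45 °C
Reagents that add atoms: none
Why: Fluoride cleaves the remaining silyl ether (desilylation) and frees the 6α-hydroxyl without touching a stereocentre.

Step 15
Reactants: 22 (E)-(2-bromovinyl)benzene; 23 tetramethyl orthocarbonate
Product: 25 trimethyl (E)-orthocinnamate [(E)-(3,3,3-trimethoxyprop-1-enyl)benzene], via styrylmagnesium bromide 24 (not isolated)
Conditions: Mg, THF, 40 °C; 23, 65 °C
Reagents that add atoms: none
Why: Tschitschibabin orthoester synthesis: the alkenyl Grignard reagent, formed with retention of the E geometry, displaces one methoxide from the orthocarbonate to give the orthocinnamate.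

Step 16
Reactants: 21 5α,7βH-eudesmane-1β,4α,6α,9β,15-pentaol; 25 trimethyl (E)-orthocinnamate
Product: 26 5α,7βH-eudesmane-1β,9β-diol 4α,6α,15-orthocinnamate (CNP0252898.2)
Conditions: 25 (1.2 equiv), camphorsulfonic acid (5 mol%), THF–CH2Cl2, rt; Et3N quench
Reagents that add atoms: none
Why: Acid-catalysed orthoester exchange under thermodynamic control closes the cage because O4 and O6 (both α and equatorial, peri across C5) and O15 (on the β-axial carbon of C4) are the only three hydroxyls that can reach one carbon, three molecules of methanol being lost, the configuration of the orthoester carbon being dictated by the cage and any mixed orthoester at the 1,9-diol reverting.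

**Compound list**

1 | 3-methylbutanal | CC(C)CC=O | starting material
2 | (E)-N-tert-butyl-3-methylbutan-1-imine | CC(C)C/C=N/C(C)(C)C | intermediate
3 | (tert-butyldimethylsilyloxy)acetaldehyde | O=CCO[Si](C)(C)C(C)(C)C | starting material
4 | lithium tert-butyl(3-methylbut-1-enyl)amide (aza-enolate of 2, geometry not defined) | CC(C)C=CN([Li])C(C)(C)C | intermediate
5 | lithium 1-(tert-butyldimethylsilyloxy)-3-[(tert-butylimino)methyl]-4-methylpentan-2-olate (diastereomer mixture, both centres lost on dehydration) | CC(C)C(C=NC(C)(C)C)C(O[Li])CO[Si](C)(C)C(C)(C)C | intermediate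
6 | (E)-4-(tert-butyldimethylsilyloxy)-2-isopropylbut-2-enal | O=C/C(C(C)C)=C/CO[Si](C)(C)C(C)(C)C | intermediate
7 | potassium (1E,3E)-4-(tert-butyldimethylsilyloxy)-2-isopropylbuta-1,3-dien-1-olate | CC(C)(C)[Si](C)(C)O/C=C/C(C(C)C)=C/[O-].[K+] | intermediate
8 | (1E,3E)-1-(tert-butyldimethylsilyloxy)-4-(tert-butyldiphenylsilyloxy)-3-isopropylbuta-1,3-diene | CC(C)(C)[Si](C)(C)O/C=C/C(C(C)C)=C/O[Si](c1ccccc1)(c1ccccc1)C(C)(C)C | intermediate
9 | 2-methoxy-6-methylphenol | COc1cccc(C)c1O | starting material
10 | 2-methoxy-6-methyl-1,4-benzoquinone | COC1=CC(=O)C=C(C)C1=O | intermediate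
11 | 9α-(tert-butyldimethylsilyloxy)-6α-(tert-butyldiphenylsilyloxy)-2-methoxy-15-nor-5β-eudesma-2,7-diene-1,4-dione | CC(C)C1=C[C@H](O[Si](C)(C)C(C)(C)C)[C@@]2(C)[C@@H]([C@@H]1O[Si](c3ccccc3)(c4ccccc4)C(C)(C)C)C(=O)C=C(OC)C2=O | intermediate
12 | 9α-(tert-butyldimethylsilyloxy)-6α-(tert-butyldiphenylsilyloxy)-2ξ-methoxy-15-nor-5β-eudesm-7-ene-1,4-dione (C2 epimers, centre removed in the same step) | CC(C)C1=C[C@H](O[Si](C)(C)C(C)(C)C)[C@@]2(C)[C@@H]([C@@H]1O[Si](c3ccccc3)(c4ccccc4)C(C)(C)C)C(=O)CC(OC)C2=O | intermediate
13 | 9α-(tert-butyldimethylsilyloxy)-6α-(tert-butyldiphenylsilyloxy)-15-nor-5β-eudesm-7-ene-1,4-dione | CC(C)C1=C[C@H](O[Si](C)(C)C(C)(C)C)[C@@]2(C)[C@@H]([C@@H]1O[Si](c3ccccc3)(c4ccccc4)C(C)(C)C)C(=O)CCC2=O | intermediate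
14 | 9α-(tert-butyldimethylsilyloxy)-6α-(tert-butyldiphenylsilyloxy)-15-nor-5α-eudesm-7-ene-1,4-dione | CC(C)C1=C[C@H](O[Si](C)(C)C(C)(C)C)[C@@]2(C)[C@H]([C@@H]1O[Si](c3ccccc3)(c4ccccc4)C(C)(C)C)C(=O)CCC2=O | intermediate
15 | 9α-(tert-butyldimethylsilyloxy)-6α-(tert-butyldiphenylsilyloxy)-5α-eudesma-4(15),7-dien-1-one | CC(C)C1=C[C@H](O[Si](C)(C)C(C)(C)C)[C@@]2(C)[C@H]([C@@H]1O[Si](c3ccccc3)(c4ccccc4)C(C)(C)C)C(=C)CCC2=O | intermediate
16 | 6α-(tert-butyldiphenylsilyloxy)-9α-hydroxy-5α-eudesma-4(15),7-dien-1-one | CC(C)C1=C[C@H](O)[C@@]2(C)[C@H]([C@@H]1O[Si](c3ccccc3)(c4ccccc4)C(C)(C)C)C(=C)CCC2=O | intermediate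
17 | 6α-(tert-butyldiphenylsilyloxy)-5α-eudesma-4(15),7-diene-1,9-dione | CC(C)C1=CC(=O)[C@@]2(C)[C@H]([C@@H]1O[Si](c3ccccc3)(c4ccccc4)C(C)(C)C)C(=C)CCC2=O | intermediate
18 | 6α-(tert-butyldiphenylsilyloxy)-4α,15-dihydroxy-5α-eudesm-7-ene-1,9-dione | CC(C)C1=CC(=O)[C@@]2(C)[C@H]([C@@H]1O[Si](c3ccccc3)(c4ccccc4)C(C)(C)C)[C@](O)(CO)CCC2=O | intermediate
19 | 6α-(tert-butyldiphenylsilyloxy)-5α-eudesm-7-ene-1β,4α,9β,15-tetraol | CC(C)C1=C[C@@H](O)[C@@]2(C)[C@H]([C@@H]1O[Si](c3ccccc3)(c4ccccc4)C(C)(C)C)[C@](O)(CO)CC[C@@H]2O | intermediate
20 | 6α-(tert-butyldiphenylsilyloxy)-5α,7βH-eudesmane-1β,4α,9β,15-tetraol | CC(C)[C@@H]1C[C@@H](O)[C@@]2(C)[C@H]([C@@H]1O[Si](c3ccccc3)(c4ccccc4)C(C)(C)C)[C@](O)(CO)CC[C@@H]2O | intermediate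
21 | 5α,7βH-eudesmane-1β,4α,6α,9β,15-pentaol | CC(C)[C@@H]1C[C@@H](O)[C@@]2(C)[C@H]([C@@H]1O)[C@](O)(CO)CC[C@@H]2O | intermediate
22 | (E)-(2-bromovinyl)benzene | Br/C=C/c1ccccc1 | starting material
23 | tetramethyl orthocarbonate | COC(OC)(OC)OC | starting material
24 | (E)-styrylmagnesium bromide | Br[Mg]/C=C/c1ccccc1 | intermediate
25 | trimethyl (E)-orthocinnamate | COC(OC)(OC)/C=C/c1ccccc1 | intermediate
26 | 5α,7βH-eudesmane-1β,9β-diol 4α,6α,15-orthocinnamate (CNP0252898.2) | CC(C)[C@@H]1C[C@@H](O)[C@@]2(C)[C@@H]3[C@@H]1O[C@]1(/C=C/c4ccccc4)OC[C@@]3(CC[C@@H]2O)O1 | target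

**Step count and risks**

Total step count: 16. Longest linear sequence: 14 steps (steps 1–3, 5–14 and 16).

Step 7 (ring-fusion equilibration). What may go wrong: the base equilibration may stop at an unfavourable cis/trans balance, or the C4 enolate may slowly lose the C6 silyloxide on prolonged heating. Fallback: the separate equilibration is dropped and C5 is set under Curtin–Hammett control during the olefination. Setting out from 13, treatment with excess Ph3P=CH2 (from Ph3PCH3Br and KOt-Bu, THF, 65 °C; Wittig methylenation) lets the basic ylide interconvert the C5 epimers while it olefinates. The trans ketone, whose C4 carbonyl is equatorial to ring A and not tucked under it, should be consumed faster, and the sequence comes back to the route at 15. It makes no new compound (none F0).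

Step 13 (directed hydrogenation). What may go wrong: poor facial selectivity, because the pseudo-equatorial 9β-hydroxyl may steer the metal too weakly against the angular methyl, or stalling through binding of the catalyst by the tetraol. Fallback: the choice of face is handed from the substrate to the catalyst. Setting out from 19, the alkene is hydrogenated under reagent control with a chiral iridium phosphino-oxazoline complex, [Ir(cod)(t-Bu-PHOX)][B(C6H3(CF3)2)4] (H2 50 bar, CH2Cl2). The ligand antipode matched to β-face delivery is chosen, and the sequence comes back to the route at 20. It makes no new compound (none F0).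

Step 5 (cycloaddition). What may go wrong: leakage of regioselectivity, because both diene termini carry silyloxy donors and only the isopropyl group and the weaker aryl silyl ether differentiate them, or desilylative conjugate addition outrunning ring closure. Fallback: the diene is polarised with a weakly donating acyl-type oxygen at C6, which is exchanged for the silyl ether only after the cycloaddition, since a β-acyloxy ketone would eliminate in the later base step.
- Setting out from 6, the potassium dienolate 7 is trapped with 2,2,2-trichloroethyl chloroformate to give (1E,3E)-1-(tert-butyldimethylsilyloxy)-3-isopropyl-4-[(2,2,2-trichloroethoxy)carbonyloxy]buta-1,3-diene F1.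
- Cycloaddition with 10 under the conditions of step 5 gives 9α-(tert-butyldimethylsilyloxy)-2-methoxy-6α-[(2,2,2-trichloroethoxy)carbonyloxy]-15-nor-5β-eudesma-2,7-diene-1,4-dione F2.
- Zn in AcOH (rt) reduces the ene-dione alkene and removes the carbonate in one operation to give 9α-(tert-butyldimethylsilyloxy)-6α-hydroxy-2ξ-methoxy-15-nor-5β-eudesm-7-ene-1,4-dione F3.
- Silylation (t-BuPh2SiCl, imidazole, DMF, 45 °C) brings the sequence back to the route at 12, which is then isolated and carried through the SmI2 cleavage of step 6 to 13.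

Further compounds
F1 | step 5 | (1E,3E)-1-(tert-butyldimethylsilyloxy)-3-isopropyl-4-[(2,2,2-trichloroethoxy)carbonyloxy]buta-1,3-diene | CC(C)(C)[Si](C)(C)O/C=C/C(C(C)C)=C/OC(=O)OCC(Cl)(Cl)Cl
F2 | step 5 | 9α-(tert-butyldimethylsilyloxy)-2-methoxy-6α-[(2,2,2-trichloroethoxy)carbonyloxy]-15-nor-5β-eudesma-2,7-diene-1,4-dione | CC(C)C1=C[C@H](O[Si](C)(C)C(C)(C)C)[C@@]2(C)[C@@H]([C@@H]1OC(=O)OCC(Cl)(Cl)Cl)C(=O)C=C(OC)C2=O
F3 | step 5 | 9α-(tert-butyldimethylsilyloxy)-6α-hydroxy-2ξ-methoxy-15-nor-5β-eudesm-7-ene-1,4-dione | CC(C)C1=C[C@H](O[Si](C)(C)C(C)(C)C)[C@@]2(C)[C@@H]([C@@H]1O)C(=O)CC(OC)C2=O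
F0 | step 7 | none | none
F0 | step 13 | none | none
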